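**Plan**
- Retrosynthesis: cut O1–C2 of the dioxane first (ring A phenol plus a para-quinone methide at C2), then the C7 propenyl C=C (aldehyde olefination), the O4–C3 aryl alkyl ether (Mitsunobu) and the ring B aryl–C2 bond (aryl Grignard plus epoxide).
- Enabling feature: with the numbering O1–C2(aryl)–C3(methyl)–O4, C4a/C8a at the fusion, OMe on C5 and propenyl on C7 (ring A = fused benzene, ring B = 4-hydroxy-3,5-dimethoxyphenyl), C2 is the benzylic carbon para to the free OH of ring B. O1–C2 is therefore the adduct of a phenol to a para-quinone methide.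
- Forward order: the ring B Grignard reagent opens (S)-propylene oxide, and the resulting alcohol is joined to the 4-OH of 5-hydroxyvanillin. Silylation, ethylidenation and desilylation give the open diphenol, and the dioxane, the only ring made, is closed last by Ag2O.
- Stereochemistry: C3 comes from (S)-propylene oxide and is inverted to (R) in the Mitsunobu step. C2 is set in the ring closure, trans to the C3 methyl under reversible addition. The (E)-alkene comes from the Julia–Kocienski olefination.

Key step: step 7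

Assumption: 5-(ethylsulfonyl)-1-phenyl-1H-tetrazole, the olefination reagent of step 5, is taken as purchasable.

**Step 1**
Reactants: 1 4-bromo-2,6-dimethoxyphenol
Product: 2 (4-bromo-2,6-dimethoxyphenoxy)(tert-butyl)dimethylsilane
Conditions: TBSCl (1.2 equiv), imidazole (2.5 equiv), DMF, rt
Reagents that add atoms: tert-butyldimethylsilyl chloride, CC(C)(C)[Si](C)(C)Cl
Why: Imidazole-promoted O-silylation of a phenol should proceed cleanly even between two methoxy groups and masks the acidic proton, which would otherwise quench the Grignard reagent of step 2, as a fluoride-labile TBS ether.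

**Step 2**
Reactants: 2 (4-bromo-2,6-dimethoxyphenoxy)(tert-butyl)dimethylsilane; 3 (S)-propylene oxide
Product: 5 (2S)-1-[4-(tert-butyldimethylsilyloxy)-3,5-dimethoxyphenyl]propan-2-ol, via aryl Grignard reagent 4 (not isolated)
Conditions: Mg turnings (1.3 equiv), I2 (cat.), THF, reflux; then CuI (10 mol %), 3 (1.3 equiv), THF, −30 to 0 °C; then H2O
Reagents that add atoms: none
Why: Magnesium insertion into the aryl bromide followed by CuI-catalysed SN2 opening of the epoxide at its unsubstituted carbon (Grignard–epoxide alkylation) forms the ring B aryl–C2 bond without touching the stereocentre, so the (S) configuration of 3 is carried unchanged into 5.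

**Step 3**
Reactants: 5 (2S)-1-[4-(tert-butyldimethylsilyloxy)-3,5-dimethoxyphenyl]propan-2-ol; 6 5-hydroxyvanillin (3,4-dihydroxy-5-methoxybenzaldehyde)
Product: 7 3-hydroxy-5-methoxy-4-{[(2R)-1-[4-(tert-butyldimethylsilyloxy)-3,5-dimethoxyphenyl]propan-2-yl]oxy}benzaldehyde
Conditions: 6 (1.2 equiv), PPh3 (1.3 equiv), DIAD (1.3 equiv, slow addition), THF, 0 °C to rt
Reagents that add atoms: none
Why: In this Mitsunobu etherification the betaine ionises the more acidic 4-OH of 6 (para to the formyl group) and that phenoxide displaces the alkoxyphosphonium of 5 in an SN2 reaction with inversion, turning the (S)-carbinol into the (R)-configured O4–C3 ether, the future C3 of the target.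

**Step 4**
Reactants: 7 3-hydroxy-5-methoxy-4-{[(2R)-1-[4-(tert-butyldimethylsilyloxy)-3,5-dimethoxyphenyl]propan-2-yl]oxy}benzaldehyde
Product: 8 3-(tert-butyldimethylsilyloxy)-5-methoxy-4-{[(2R)-1-[4-(tert-butyldimethylsilyloxy)-3,5-dimethoxyphenyl]propan-2-yl]oxy}benzaldehyde
Conditions: TBSCl (1.3 equiv), imidazole (2.5 equiv), DMF, rt
Reagents that add atoms: tert-butyldimethylsilyl chloride, CC(C)(C)[Si](C)(C)Cl
Why: Standard imidazole-promoted silylation caps the remaining ring A phenol so that no acidic proton consumes the sulfonyl carbanion or deactivates the aldehyde as its phenoxide in step 5.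

**Step 5**
Reactants: 8 3-(tert-butyldimethylsilyloxy)-5-methoxy-4-{[(2R)-1-[4-(tert-butyldimethylsilyloxy)-3,5-dimethoxyphenyl]propan-2-yl]oxy}benzaldehyde
Product: 9 tert-butyl(2-{[(2R)-1-[4-(tert-butyldimethylsilyloxy)-3,5-dimethoxyphenyl]propan-2-yl]oxy}-3-methoxy-5-[(E)-prop-1-enyl]phenoxy)dimethylsilane
Conditions: 5-(ethylsulfonyl)-1-phenyl-1H-tetrazole (1.3 equiv), KN(SiMe3)2 (1.25 equiv), DME, −60 °C; then 8, −60 °C to rt
Reagents that add atoms: 5-(ethylsulfonyl)-1-phenyl-1H-tetrazole, CCS(=O)(=O)c1nnnn1-c1ccccc1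
Why: In this Julia–Kocienski olefination the potassium-metallated ethyl phenyltetrazolyl sulfone adds to the non-enolisable aryl aldehyde, Smiles rearrangement and loss of SO2 and tetrazololate follow, and with aromatic aldehydes this sequence should favour the conjugated (E)-propenyl alkene.

**Step 6**
Reactants: 9 tert-butyl(2-{[(2R)-1-[4-(tert-butyldimethylsilyloxy)-3,5-dimethoxyphenyl]propan-2-yl]oxy}-3-methoxy-5-[(E)-prop-1-enyl]phenoxy)dimethylsilane
Product: 10 2-{[(2R)-1-(4-hydroxy-3,5-dimethoxyphenyl)propan-2-yl]oxy}-3-methoxy-5-[(E)-prop-1-enyl]phenol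
Conditions: Bu4NF (2.4 equiv), AcOH (2.4 equiv), THF, 0 °C, Ar
Reagents that add atoms: none
Why: Fluoride-induced cleavage of both aryl silyl ethers, driven by the Si–F bond, should free the two phenols, with AcOH buffering the phenoxides so that the electron-rich diphenol is not air-oxidised and the alkene and the stereocentre are untouched.

**Step 7**
Reactants: 10 2-{[(2R)-1-(4-hydroxy-3,5-dimethoxyphenyl)propan-2-yl]oxy}-3-methoxy-5-[(E)-prop-1-enyl]phenol
Product: 12 4-{(2R,3R)-5-methoxy-3-methyl-7-[(E)-prop-1-enyl]-2,3-dihydro-1,4-benzodioxin-2-yl}-2,6-dimethoxyphenol, via para-quinone methide 11 (not isolated)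
Conditions: Ag2O (1.1 equiv), dry toluene–acetone 2:1 (0.01 M), rt, dark, Ar; filtration through Celite
Reagents that add atoms: none
Why: Ag2O should remove two electrons and two protons from the ring B phenol, whose phenoxyl radical has both ortho positions blocked by methoxy groups and the para position by the alkyl chain, so it can only lose the benzylic hydrogen and give para-quinone methide 11. The ring A hydroxyl O1-H then adds to the exocyclic methide carbon in an oxa-conjugate addition that restores the aromaticity of ring B and forms the O1–C2 bond; the closest known reaction type is the Ag2O oxidation of 4-alkyl-2,6-dimethoxyphenols to quinone methides together with the phenol-to-methide ring closure that ends Ag2O-mediated benzodioxane neolignan couplings. The dioxane ring closes in a 6-exo-trig mode. The new stereocentre C2 is controlled by the fixed (R)-C3 methyl group: closure through the half-chair that keeps methyl and aryl pseudo-equatorial gives the 2,3-trans (2R,3R) isomer, and because the product keeps the free para-hydroxyl the addition is reversible through 11, so the trans isomer should accumulate (a short exposure to K2CO3 in acetone would complete the equilibration if needed). The step needs oxidation of ring B before ring A, which is secured by the two flanking methoxy groups and the para C–H of ring B against a less electron-rich ring A phenol that cannot form a methide (O4 para to the propenyl chain is alkylated, O1-H is meta to it), and the near-stoichiometric amount of Ag2O limits a second oxidation at C2.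

**Compound list**
1 | 4-bromo-2,6-dimethoxyphenol | COc1cc(Br)cc(OC)c1O | starting material
2 | (4-bromo-2,6-dimethoxyphenoxy)(tert-butyl)dimethylsilane | COc1cc(Br)cc(OC)c1O[Si](C)(C)C(C)(C)C | intermediate
3 | (S)-propylene oxide, (2S)-2-methyloxirane | C[C@H]1CO1 | starting material
4 | [4-(tert-butyldimethylsilyloxy)-3,5-dimethoxyphenyl]magnesium bromide | COc1cc([Mg]Br)cc(OC)c1O[Si](C)(C)C(C)(C)C | intermediate
5 | (2S)-1-[4-(tert-butyldimethylsilyloxy)-3,5-dimethoxyphenyl]propan-2-ol | C[C@H](O)Cc1cc(OC)c(O[Si](C)(C)C(C)(C)C)c(OC)c1 | intermediate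
6 | 5-hydroxyvanillin (3,4-dihydroxy-5-methoxybenzaldehyde) | COc1cc(C=O)cc(O)c1O | starting material
7 | 3-hydroxy-5-methoxy-4-{[(2R)-1-[4-(tert-butyldimethylsilyloxy)-3,5-dimethoxyphenyl]propan-2-yl]oxy}benzaldehyde | O=Cc1cc(OC)c(O[C@H](C)Cc2cc(OC)c(O[Si](C)(C)C(C)(C)C)c(OC)c2)c(O)c1 | intermediate
8 | 3-(tert-butyldimethylsilyloxy)-5-methoxy-4-{[(2R)-1-[4-(tert-butyldimethylsilyloxy)-3,5-dimethoxyphenyl]propan-2-yl]oxy}benzaldehyde | O=Cc1cc(OC)c(O[C@H](C)Cc2cc(OC)c(O[Si](C)(C)C(C)(C)C)c(OC)c2)c(O[Si](C)(C)C(C)(C)C)c1 | intermediate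
9 | tert-butyl(2-{[(2R)-1-[4-(tert-butyldimethylsilyloxy)-3,5-dimethoxyphenyl]propan-2-yl]oxy}-3-methoxy-5-[(E)-prop-1-enyl]phenoxy)dimethylsilane | C/C=C/c1cc(OC)c(O[C@H](C)Cc2cc(OC)c(O[Si](C)(C)C(C)(C)C)c(OC)c2)c(O[Si](C)(C)C(C)(C)C)c1 | intermediate
10 | 2-{[(2R)-1-(4-hydroxy-3,5-dimethoxyphenyl)propan-2-yl]oxy}-3-methoxy-5-[(E)-prop-1-enyl]phenol | C/C=C/c1cc(OC)c(O[C@H](C)Cc2cc(OC)c(O)c(OC)c2)c(O)c1 | intermediate
11 | 4-[(2R)-2-{2-hydroxy-6-methoxy-4-[(E)-prop-1-enyl]phenoxy}propylidene]-2,6-dimethoxycyclohexa-2,5-dien-1-one | C/C=C/c1cc(OC)c(O[C@H](C)C=C2C=C(OC)C(=O)C(OC)=C2)c(O)c1 | intermediate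
12 | 4-{(2R,3R)-5-methoxy-3-methyl-7-[(E)-prop-1-enyl]-2,3-dihydro-1,4-benzodioxin-2-yl}-2,6-dimethoxyphenol | C/C=C/c1cc(OC)c2c(c1)O[C@H](c1cc(OC)c(O)c(OC)c1)[C@@H](C)O2 | target

**Step count**
Total steps: 7. Longest linear sequence: 7 steps (1 to 12).

**Steps most likely to fail**

Step 7. The oxidation may not stop cleanly at the closed product. The product's own ring B phenol can be oxidised a second time at C2. Radical coupling through a ring A phenoxyl can compete. Methide 11 can also tautomerise to the aryl enol ether, which would erase C3. The fallback reaches the same methide without any oxidant, from a benzylic alcohol; it sets out from 6 (with bromide 2 as the second component) and comes back at 12.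
- Mitsunobu reaction of 6 with ethyl (S)-lactate (PPh3, DIAD, THF) at the 4-OH, with inversion, should give ethyl (2R)-2-(4-formyl-2-hydroxy-6-methoxyphenoxy)propanoate F1.
- Silylation (TBSCl, imidazole, DMF) gives ethyl (2R)-2-[2-(tert-butyldimethylsilyloxy)-4-formyl-6-methoxyphenoxy]propanoate F2.
- Julia–Kocienski ethylidenation under the conditions of step 5, with the sulfone metallated before the aldehyde is added, gives ethyl (2R)-2-{2-(tert-butyldimethylsilyloxy)-6-methoxy-4-[(E)-prop-1-enyl]phenoxy}propanoate F3.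
- Reduction with i-Bu2AlH in CH2Cl2 at −78 °C should stop at (2R)-2-{2-(tert-butyldimethylsilyloxy)-6-methoxy-4-[(E)-prop-1-enyl]phenoxy}propanal F4.
- The aryllithium made from 2 (n-BuLi, THF, −78 °C) adds to F4 to give (2R)-1-[4-(tert-butyldimethylsilyloxy)-3,5-dimethoxyphenyl]-2-{2-(tert-butyldimethylsilyloxy)-6-methoxy-4-[(E)-prop-1-enyl]phenoxy}propan-1-ol F5 as a mixture of C1 epimers, which is of no consequence.
- Bu4NF/AcOH frees both phenols to give 4-[(2R)-1-hydroxy-2-{2-hydroxy-6-methoxy-4-[(E)-prop-1-enyl]phenoxy}propyl]-2,6-dimethoxyphenol F6.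
- A catalytic amount of TsOH in CH2Cl2 at 0 °C ionises the para-hydroxybenzylic alcohol to the protonated form of 11, which should close to 12 under thermodynamic (trans) control.

Step 3. Site selectivity between the two hydroxyls of 6 may be poor, or a second alkylation may follow at the 3-OH, since the 4-oxygen is flanked on both sides. The fallback removes the second hydroxyl from the coupling partner; it sets out from 5 and comes back at 10.
- Mitsunobu reaction of 5 with 5-bromovanillin (3-bromo-4-hydroxy-5-methoxybenzaldehyde), a single and more acidic phenol, should give 3-bromo-5-methoxy-4-{[(2R)-1-[4-(tert-butyldimethylsilyloxy)-3,5-dimethoxyphenyl]propan-2-yl]oxy}benzaldehyde F7 with the same inversion.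
- Julia–Kocienski ethylidenation as in step 5 gives tert-butyl{4-[(2R)-2-{2-bromo-6-methoxy-4-[(E)-prop-1-enyl]phenoxy}propyl]-2,6-dimethoxyphenoxy}dimethylsilane F8.
- Palladium-catalysed hydroxylation of the aryl bromide (Pd2(dba)3, t-BuXPhos, KOH, 1,4-dioxane–H2O, 100 °C, Ar) installs O1-H, while the hot aqueous KOH also cleaves the ring B aryl silyl ether, so that acidification should deliver 10 directly.

Step 5. The (E)-selectivity of the elimination stage may erode, leaving (Z)-alkene that would be carried into the target. The fallback separates C=C formation from geometry control; it sets out from 8 and comes back at 9.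
- A Wittig reaction of 8 with the ylide from ethyltriphenylphosphonium bromide (n-BuLi, THF, −78 °C to rt) gives the alkene without selectivity for (E), largely as tert-butyl(2-{[(2R)-1-[4-(tert-butyldimethylsilyloxy)-3,5-dimethoxyphenyl]propan-2-yl]oxy}-3-methoxy-5-[(Z)-prop-1-enyl]phenoxy)dimethylsilane F9.
- Catalytic PdCl2(MeCN)2 in CH2Cl2 at rt then isomerises the mixture to the thermodynamically preferred conjugated (E)-alkene 9.

**Further compounds**
F1 | step 7 | ethyl (2R)-2-(4-formyl-2-hydroxy-6-methoxyphenoxy)propanoate | CCOC(=O)[C@@H](C)Oc1c(O)cc(C=O)cc1OC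
F2 | step 7 | ethyl (2R)-2-[2-(tert-butyldimethylsilyloxy)-4-formyl-6-methoxyphenoxy]propanoate | CCOC(=O)[C@@H](C)Oc1c(O[Si](C)(C)C(C)(C)C)cc(C=O)cc1OC
F3 | step 7 | ethyl (2R)-2-{2-(tert-butyldimethylsilyloxy)-6-methoxy-4-[(E)-prop-1-enyl]phenoxy}propanoate | CCOC(=O)[C@@H](C)Oc1c(O[Si](C)(C)C(C)(C)C)cc(/C=C/C)cc1OC
F4 | step 7 | (2R)-2-{2-(tert-butyldimethylsilyloxy)-6-methoxy-4-[(E)-prop-1-enyl]phenoxy}propanal | O=C[C@@H](C)Oc1c(O[Si](C)(C)C(C)(C)C)cc(/C=C/C)cc1OC
F5 | step 7 | (2R)-1-[4-(tert-butyldimethylsilyloxy)-3,5-dimethoxyphenyl]-2-{2-(tert-butyldimethylsilyloxy)-6-methoxy-4-[(E)-prop-1-enyl]phenoxy}propan-1-ol (both C1 epimers) | C/C=C/c1cc(OC)c(O[C@H](C)C(O)c2cc(OC)c(O[Si](C)(C)C(C)(C)C)c(OC)c2)c(O[Si](C)(C)C(C)(C)C)c1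
F6 | step 7 | 4-[(2R)-1-hydroxy-2-{2-hydroxy-6-methoxy-4-[(E)-prop-1-enyl]phenoxy}propyl]-2,6-dimethoxyphenol (both C1 epimers) | C/C=C/c1cc(OC)c(O[C@H](C)C(O)c2cc(OC)c(O)c(OC)c2)c(O)c1
F7 | step 3 | 3-bromo-5-methoxy-4-{[(2R)-1-[4-(tert-butyldimethylsilyloxy)-3,5-dimethoxyphenyl]propan-2-yl]oxy}benzaldehyde | O=Cc1cc(OC)c(O[C@H](C)Cc2cc(OC)c(O[Si](C)(C)C(C)(C)C)c(OC)c2)c(Br)c1
F8 | step 3 | tert-butyl{4-[(2R)-2-{2-bromo-6-methoxy-4-[(E)-prop-1-enyl]phenoxy}propyl]-2,6-dimethoxyphenoxy}dimethylsilane | C/C=C/c1cc(OC)c(O[C@H](C)Cc2cc(OC)c(O[Si](C)(C)C(C)(C)C)c(OC)c2)c(Br)c1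
F9 | step 5 | tert-butyl(2-{[(2R)-1-[4-(tert-butyldimethylsilyloxy)-3,5-dimethoxyphenyl]propan-2-yl]oxy}-3-methoxy-5-[(Z)-prop-1-enyl]phenoxy)dimethylsilane | C/C=C\c1cc(OC)c(O[C@H](C)Cc2cc(OC)c(O[Si](C)(C)C(C)(C)C)c(OC)c2)c(O[Si](C)(C)C(C)(C)C)c1
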